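(Readings and results were generated by integration for an exercise.)

Substrate in the autumn flask is down 15 percentage points at 80.0 min, against a scatter of 1 point, and from that fall I must judge whether the next run can carry less partner.

| flask | substrate | partner | remark | time |
|---|---|---|---|---|
| autumn | 1.8 M | 1.98 M | the very flask that is asked about, followed so far |  |
| flask | 1.8 M | 1.98 M |  | 3.0 h |

autumn run (percent of the substrate charged)

| time / min | substrate / % | single product / % |
|---|---|---|
| 6.00 | 99.3 | 0 |
| 10.0 | 99.4 | 0.9 |
| 15.0 | 96.2 | 2.8 |
| 25.0 | 96.8 | 2.1 |
| 40.0 | 93.3 | 3.7 |
| 80.0 | 85.2 | 9.1 |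

(standard deviation of a reading: 1 percentage point)



* the substrate standing at 3.0 h, as a percentage of the substrate charged
* the single product standing at 3.0 h, as a percentage of the substrate charged
* the bis adduct standing at 3.0 h, as a percentage of the substrate charged
* the tris adduct standing at 3.0 h, as a percentage of the substrate charged

By charge, substrate is the limiting reagent of this flask, so I count everything in fractions of the substrate charge: a is the substrate left, r = 1.10 is the partner charged, and x = 0.100 is the partner over. If one partner goes with each substrate, partner stands at a + x and da/dt = −κ·a·(a + x), which integrates in closed form to a = x/(r·exp(xκt) − 1). I call κ the charge clock: the fractional loss of substrate per hour with substrate and partner each at one full substrate charge. Solving the closed form at the last reading gives κ = 0.118 h⁻¹, a reading that carries the scatter. Taken to 3.0 h, it leaves a = 71.7%. In this count a changed partner charge enters through r and x, so this κ prices a cut, and I hold the charge until the flask has been read at 3.0 h.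

The forecast, which “gives an exposure of about 0.3”, says substrate 74%, single product 13.5%, bis adduct 11% and tris adduct 1.5%, its substrate standing above mine.

The flask gives substrate 73.6%, single product 14.4%, bis adduct 0.364% and tris adduct 0.0728%, by this scheme:

    substrate + by-product → side product (k = 0.0120 M⁻¹ min⁻¹)
    partner + bis adduct → tris adduct + by-product (k = 0.00220 M⁻¹ min⁻¹)
    partner + single product → bis adduct + by-product (k = 2.40 × 10⁻⁴ M⁻¹ min⁻¹)
    partner ⇌ dormant form (K = 1.20, k = 0.00380 min⁻¹)
    substrate + partner → single product + by-product (k = 6.80 × 10⁻⁴ M⁻¹ min⁻¹)
    bis adduct ⇌ isomer of the product (K = 12.0, k = 7.70 × 10⁻⁴ min⁻¹)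

My 71.7% lies 1.9 points below that substrate, although partner in this flask stands at 50.7% of its own charge, with 0.699 M of dormant form beside it, where my count held 74.3% partner and no dormant form. The same κ, with r = 0.439 for a neighbouring flask charged with 0.79 M partner and the same substrate, reckons 87.7% substrate left at 3.0 h, and that neighbouring flask stands at 88.6%.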